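A direct plan would convert safranal A1 into safranyl phenyl sulfone A2, set C3 by asymmetric hydroboration–oxidation of the ring diene followed by silylation to give silyl ether A3, and for ring B oxidise A3 at C4 to enone A4 and reduce it again with a bulky hydride.
The carbanions of the two C10 sulfones would be added in turn to crocetindial A5, and both triple bonds would be made last by double elimination from the C40 bis(sulfone) A6, before desilylation.
First weakness, the asymmetric hydroboration of A2 that would lead to A3: it would be the only source of absolute configuration in a sequence that starts from achiral A1, yet it would act on a cyclic cis-alkene inside a 1,3-diene, where diisopinocampheylborane gives uncertain regio- and enantiocontrol.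
Second weakness, the allylic C–H oxidation of A3 to A4 and the reduction that follows: two redox steps that would build no skeleton, with C4 set only by reagent approach to a ketone.
Third weakness, the double elimination from A6: a large excess of KOt-Bu would act on the complete C40 polyene built on A5 while an ionisable allylic oxygen at C4' sits next to a vinyl sulfone, so vinylogous loss of that oxygen and E/Z scrambling would threaten at the last C–C stage.

Retrosynthetic overview
Both rings would come from one building block, (S)-phorenol, made from ketoisophorone by a single catalytic asymmetric transfer hydrogenation; the skeleton is cut at C6–C7 and C6'–C7', so both triple bonds are carried in ready-made in a C22 heptaenediyne.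
Ring A (C1'–C6') is attached as its enol triflate by Sonogashira coupling; ring B is attached as the unrearranged enone by acetylide 1,2-addition, before its C5=C6 bond exists.
The key step turns that 1,2-adduct into ring B: ionisation at C6 and delivery of the carbonyl oxygen of the C3 Boc group to C4 move the ring alkene from C4=C5 to C5=C6 (into conjugation with C7≡C8), install O-4 and set C4 cis to C3, leaving the diol as a cyclic carbonate.
No hydroboration, no C–H oxidation/reduction pair and no late elimination are needed: C3 and C3' come from one catalytic reduction, C4 by relay from C3 without a redox change, and the end game is a saponification.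
No carbocycle is formed in the route; the only ring closed is the temporary five-membered carbonate of the key step.

Key step: step 8

Assumption: the (S,S)-configured transfer-hydrogenation catalyst is taken to give the (S)-alcohol by analogy with aryl ketones (ring alkene in the place of the aryl group); if the sense is the opposite, the (R,R) catalyst is used and nothing else changes.

Step 1
Reactants: 1 ketoisophorone (2,6,6-trimethylcyclohex-2-ene-1,4-dione)
Product: 2 (S)-phorenol [(4S)-4-hydroxy-2,6,6-trimethylcyclohex-2-en-1-one]
Conditions: RuCl[(S,S)-TsDPEN](p-cymene) (TsDPEN = N-tosyl-1,2-diphenylethane-1,2-diamine; 1 mol %), i-PrOH, 23 °C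
Reagents that add atoms: none
Why: Noyori-type asymmetric transfer hydrogenation should reduce only the C4 carbonyl, since the C1 carbonyl is shielded by the gem-dimethyl carbon and the methyl-bearing alkene carbon, and the chiral ruthenium hydride selects the enantioface; this single centre later serves as C3 of ring B and C3' of ring A.

Step 2
Reactants: 2 (S)-phorenol
Product: 3 tert-butyl (1S)-3,5,5-trimethyl-4-oxocyclohex-2-en-1-yl carbonate
Conditions: Boc2O (1.2 equiv), 4-(dimethylamino)pyridine (5 mol %), Et3N, CH2Cl2, 0 → 23 °C
Reagents that add atoms: di-tert-butyl dicarbonate CC(C)(C)OC(=O)OC(=O)OC(C)(C)C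
Why: Nucleophile-catalysed O-acylation (tert-butoxycarbonylation) of the secondary alcohol leaves the stereocentre untouched, and the Boc group is chosen because it protects O-3' in ring A and is the internal oxygen nucleophile for C4 in ring B.

Step 3
Reactants: 3 enone carbonate (the part not used in step 7)
Product: 4 tert-butyl (1R)-3,3,5-trimethyl-4-oxocyclohexyl carbonate (both epimers at the methyl-bearing carbon)
Conditions: Cu(OAc)2·H2O (3 mol %), 1,2-bis(diphenylphosphino)benzene (3 mol %), (EtO)2MeSiH (1.5 equiv), t-BuOH (1.5 equiv), toluene, 0 → 23 °C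
Reagents that add atoms: none
Why: Copper hydride-catalysed conjugate (1,4-) reduction delivers hydride to the β-carbon and tert-butanol protonates the copper enolate, which avoids the hydrogenolysis of the allylic C–O bond that hydrogenation over palladium could cause; the new methyl-bearing centre is a mixture that does not matter because it becomes sp2 in step 4, and the carbinol centre is untouched (its label becomes R only by CIP ranking).

Step 4
Reactants: 4 saturated ketone carbonate
Product: 6 (4R)-4-[(tert-butoxycarbonyl)oxy]-2,6,6-trimethylcyclohex-1-en-1-yl trifluoromethanesulfonate, via lithium enolate 5 (not isolated)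
Conditions: LiN(i-Pr)2 (1.1 equiv), THF, −78 °C; PhNTf2 (1.1 equiv), −78 → 0 °C; aq. NH4Cl
Reagents that add atoms: N-phenylbis(trifluoromethanesulfonimide) O=S(=O)(N(c1ccccc1)S(=O)(=O)C(F)(F)F)C(F)(F)F; lithium diisopropylamide [Li]N(C(C)C)C(C)C (lithium of 5 only)
Why: Enol triflate formation by O-sulfonylation of a lithium enolate: the ketone has only one α-hydrogen (the other α-carbon is quaternary), so both epimers of 4 give the same tetrasubstituted enolate, and the carbonate sits on the γ-carbon of the ketone, so no E1cB elimination path exists.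

Step 5
Reactants: 7 all-E crocetindial (2,6,11,15-tetramethylhexadeca-2,4,6,8,10,12,14-heptaenedial)
Product: 8 (3E,5E,7E,9E,11E,13E,15E)-3,7,12,16-tetramethyloctadeca-3,5,7,9,11,13,15-heptaene-1,17-diyne
Conditions: Me3SiCHN2 (2.4 equiv), LiN(i-Pr)2 (2.4 equiv), THF, −78 °C; 7 (suspension in THF), −78 → 0 °C, dark; aq. NH4Cl
Reagents that add atoms: trimethylsilyldiazomethane C[Si](C)(C)C=[N+]=[N-]
Why: Colvin rearrangement (Peterson-type olefination to a diazoalkene, loss of N2 and 1,2-hydrogen shift of the alkylidene carbene) homologates each aldehyde to a terminal alkyne in an aprotic medium, so both triple bonds of the target exist from here on and no C=C bond of the all-E chain is made or broken.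

Step 6
Reactants: 6 ring A enol triflate; 8 C22 heptaenediyne (3 equiv)
Product: 9 tert-butyl (1R)-3,5,5-trimethyl-4-[(3E,5E,7E,9E,11E,13E,15E)-3,7,12,16-tetramethyloctadeca-3,5,7,9,11,13,15-heptaene-1,17-diyn-1-yl]cyclohex-3-en-1-yl carbonate (ring A joined, far end a free terminal alkyne)
Conditions: Pd(PPh3)4 (5 mol %), CuI (10 mol %), Et3N, DMF, 45 °C, Ar, dark; excess 8 recovered by chromatography
Reagents that add atoms: none
Why: Sonogashira coupling of a 2,6,6-trimethylcyclohexenyl triflate with a terminal enyne, a well-precedented pairing, forms C6'–C7' after oxidative addition of the triflate to zerovalent palladium; the excess of the symmetrical diyne should favour mono-coupling, and the Boc carbonate is homoallylic and so is not ionised by palladium.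

Step 7
Reactants: 9 C31 terminal alkyne; 3 enone carbonate (1.5 equiv)
Product: 12 C40 tertiary propargylic alcohol in which the alkyne terminus of the ring A enyne chain carries the (4S)-4-[(tert-butoxycarbonyl)oxy]-1-hydroxy-2,6,6-trimethylcyclohex-2-en-1-yl group (3S,3'R; both epimers at C6), via lithium acetylide 10 (not isolated), via lithium alkoxide 11 (not isolated)
Conditions: 9, LiN(i-Pr)2 (1.05 equiv), THF, −78 °C; 3, −78 → −40 °C; aq. NH4Cl; rapid filtration through Et3N-washed silica, used at once
Reagents that add atoms: lithium diisopropylamide [Li]N(C(C)C)C(C)C (lithium of 10 and 11 only)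
Why: 1,2-Addition of a lithium acetylide to the enone carbonyl, which has no α-hydrogen and is known to accept acetylides despite its flanking methyl groups, forms C6–C7; the tert-butyl carbonates are poor electrophiles at −78 °C, and the configuration of the new carbinol centre C6 does not matter because step 8 erases it.

Step 8
Reactants: 12 C40 tertiary alcohol
Product: 13 (3S,4R,3'R)-7,8,7',8'-tetradehydro-β,β-carotene-3,4,3'-triol 3,4-cyclic carbonate 3'-(tert-butyl carbonate) (all-E)
Conditions: (±)-camphor-10-sulfonic acid (10 mol %), 4 Å MS, CH2Cl2, −40 → −10 °C, Ar, dark; Et3N quench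
Reagents that add atoms: none
Why: Proposed new method: acid ionises the tertiary C6 hydroxyl, which is both allylic (C4=C5) and propargylic (C7≡C8), to a delocalised cation, and the carbonyl oxygen of the C3 tert-butyl carbonate attacks C4 to give a 2-tert-butoxy-1,3-dioxolan-2-ylium ion that loses its tert-butyl group as isobutene; the closest known reaction types are the acid-catalysed tertiary-to-secondary allylic rearrangement of 1-alkynyl-2,6,6-trimethylcyclohex-2-en-1-ols and the capture of carbocations and iodonium ions by tert-butyl carbonates to give cyclic carbonates. The only ring closed is the five-membered carbonate bridging O-3 and O-4, formed in a 5-exo mode onto the terminus of the allyl cation. C4 is the only new stereocentre and is controlled by C3: the short two-atom tether should reach only the lobe of C4 on its own face, so the carbonate should be cis-fused and 4R should follow from 3S whatever the configuration at C6, since both C6 epimers give the same cation. The step needs capture at C4 in preference to C6, C8 and the chain positions that share the charge, and in preference to proton loss; this is secured by the intramolecular nucleophile and by the fact that capture of water elsewhere is reversible while loss of isobutene is not, the product having C5=C6 in conjugation with the whole chromophore. Molecular sieves keep water low to suppress Meyer–Schuster hydration at C8, and the remote secondary Boc carbonate on ring A has no cation within reach and should survive catalytic acid at low temperature (its loss would only anticipate step 9).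

Step 9
Reactants: 13 protected C40 carbonate
Product: 14 (3S,4R,3'R)-7,8,7',8'-tetradehydro-β,β-carotene-3,4,3'-triol (all-E), the target
Conditions: KOH (5% in MeOH), THF, 23 → 40 °C, Ar, dark; crystallisation or HPLC removes any Z isomers
Reagents that add atoms: none
Why: Saponification (acyl–oxygen cleavage of the cyclic carbonate and of the tert-butyl carbonate by hydroxide/methoxide) is the standard, polyene-tolerant deprotection of carotenol esters, needs no acid or fluoride, and leaves the ionisable allylic C4–OH and all three stereocentres untouched.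

Compound list
1 | ketoisophorone (2,6,6-trimethylcyclohex-2-ene-1,4-dione) | CC1=CC(=O)CC(C)(C)C1=O | starting material
2 | (S)-phorenol, (4S)-4-hydroxy-2,6,6-trimethylcyclohex-2-en-1-one | O=C1C(C)=C[C@@H](O)CC1(C)C | intermediate
3 | tert-butyl (1S)-3,5,5-trimethyl-4-oxocyclohex-2-en-1-yl carbonate | O=C1C(C)=C[C@@H](OC(=O)OC(C)(C)C)CC1(C)C | intermediate
4 | tert-butyl (1R)-3,3,5-trimethyl-4-oxocyclohexyl carbonate (epimers at the methyl-bearing carbon) | O=C1C(C)C[C@@H](OC(=O)OC(C)(C)C)CC1(C)C | intermediate
5 | lithium enolate of 4 | [Li]OC1=C(C)C[C@@H](OC(=O)OC(C)(C)C)CC1(C)C | intermediate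
6 | (4R)-4-[(tert-butoxycarbonyl)oxy]-2,6,6-trimethylcyclohex-1-en-1-yl trifluoromethanesulfonate | CC1=C(OS(=O)(=O)C(F)(F)F)C(C)(C)C[C@H](OC(=O)OC(C)(C)C)C1 | intermediate
7 | all-E crocetindial | O=C/C(C)=C/C=C/C(C)=C/C=C/C=C(C)/C=C/C=C(\C)C=O | starting material
8 | (3E,5E,7E,9E,11E,13E,15E)-3,7,12,16-tetramethyloctadeca-3,5,7,9,11,13,15-heptaene-1,17-diyne | C#C/C(C)=C/C=C/C(C)=C/C=C/C=C(C)/C=C/C=C(\C)C#C | intermediate
9 | ring A C31 terminal alkyne, tert-butyl (1R)-3,5,5-trimethyl-4-(3,7,12,16-tetramethyloctadeca-3,5,7,9,11,13,15-heptaene-1,17-diyn-1-yl)cyclohex-3-en-1-yl carbonate (all-E) | CC1=C(C#C/C(C)=C/C=C/C(C)=C/C=C/C=C(C)/C=C/C=C(\C)C#C)C(C)(C)C[C@H](OC(=O)OC(C)(C)C)C1 | intermediate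
10 | lithium acetylide of 9 | CC1=C(C#C/C(C)=C/C=C/C(C)=C/C=C/C=C(C)/C=C/C=C(\C)C#C[Li])C(C)(C)C[C@H](OC(=O)OC(C)(C)C)C1 | intermediate
11 | lithium alkoxide of 12 | CC1=C(C#C/C(C)=C/C=C/C(C)=C/C=C/C=C(C)/C=C/C=C(\C)C#CC2(O[Li])C(C)=C[C@@H](OC(=O)OC(C)(C)C)CC2(C)C)C(C)(C)C[C@H](OC(=O)OC(C)(C)C)C1 | intermediate
12 | C40 tertiary alcohol (3S,3'R; C6 epimers), ring B precursor with C4=C5, 6-OH and 3-OBoc | CC1=C(C#C/C(C)=C/C=C/C(C)=C/C=C/C=C(C)/C=C/C=C(\C)C#CC2(O)C(C)=C[C@@H](OC(=O)OC(C)(C)C)CC2(C)C)C(C)(C)C[C@H](OC(=O)OC(C)(C)C)C1 | intermediate
13 | (3S,4R,3'R)-7,8,7',8'-tetradehydro-β,β-carotene-3,4,3'-triol 3,4-cyclic carbonate 3'-(tert-butyl carbonate) | CC1=C(C#C/C(C)=C/C=C/C(C)=C/C=C/C=C(C)/C=C/C=C(\C)C#CC2=C(C)[C@H]3OC(=O)O[C@H]3CC2(C)C)C(C)(C)C[C@H](OC(=O)OC(C)(C)C)C1 | intermediate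
14 | (3S,4R,3'R)-7,8,7',8'-tetradehydro-β,β-carotene-3,4,3'-triol | CC1=C(C#C/C(C)=C/C=C/C(C)=C/C=C/C=C(C)/C=C/C=C(\C)C#CC2=C(C)[C@@H](O)[C@@H](O)CC2(C)C)C(C)(C)C[C@H](O)C1 | target

Total step count: 9. Longest linear sequence: 8 steps (steps 1, 2, 3, 4, 6, 7, 8, 9); step 5 is a one-step side branch.

Steps most likely to fail

Step 8 (proposed new method). The delocalised cation may lose a proton (from C3 or from a chain methyl, a retro-type dehydration) or be hydrated at C8 and tautomerise (Meyer–Schuster) faster than the weakly nucleophilic carbonate closes on C4; bond rotation in the cation may also scramble E/Z geometry. The fallback uses known reactions and sets out from 12. Triphenylsilyl perrhenate Ph3SiOReO3 (cat.) in Et2O at −50 → 0 °C shifts the hydroxyl from C6 to C4 by the [3,3] rearrangement of an allylic perrhenate ester, without free acid. This should give the (3S,4R,3'R)-4-hydroxy 3,3'-bis(tert-butyl carbonate) F1 together with its (4S) epimer F2, which are separated by chromatography. Catalytic KOt-Bu in THF at 0 °C then closes the cis isomer F1 onto its neighbouring Boc group with loss of tert-butanol, which comes back to the route at 13. The trans isomer F2 is re-equilibrated at C4 with the same rhenium catalyst and recycled.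

Step 6. Oxidative addition of the tetrasubstituted, doubly flanked triflate may be slow, so that copper-mediated alkyne homocoupling and coupling at both ends of the diyne compete. The fallback sets out from 4 and 8 and forms C6'–C7' by carbonyl addition instead of cross-coupling. Diyne 8 (excess) is mono-lithiated with LiN(i-Pr)2 in THF at −78 °C and added to ketone 4 to give, after aqueous quench, the tertiary propargylic alcohol tert-butyl (1R)-4-hydroxy-3,3,5-trimethyl-4-(3,7,12,16-tetramethyloctadeca-3,5,7,9,11,13,15-heptaene-1,17-diyn-1-yl)cyclohexyl carbonate F3. Dehydration of F3 with POCl3 in pyridine can go only toward the single β-hydrogen at C5' and gives the conjugated enyne, which comes back to the route at 9.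

Step 5. The lithiated diazo reagent may add in a conjugate or dipolar fashion to the dienal termini, and the low solubility of the dialdehyde at −78 °C may stop the reaction at mono-homologation. The fallback sets out from 7 and uses the Corey–Fuchs sequence. CBr4 and PPh3 in CH2Cl2 at 0 °C, which tolerate a suspension, give the bis(dibromoolefin) (3E,5E,7E,9E,11E,13E,15E)-1,1,18,18-tetrabromo-3,7,12,16-tetramethyloctadeca-1,3,5,7,9,11,13,15,17-nonaene F4. n-BuLi (4.2 equiv) in THF at −78 °C, then water, converts F4 by Fritsch–Buttenberg–Wiechell rearrangement into the diyne, which comes back to the route at 8.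

Further compounds
F1 | step 8 | (3S,4R,3'R)-4-hydroxy-7,8,7',8'-tetradehydro-β,β-carotene-3,3'-diyl bis(tert-butyl carbonate) (cis) | CC1=C(C#C/C(C)=C/C=C/C(C)=C/C=C/C=C(C)/C=C/C=C(\C)C#CC2=C(C)[C@@H](O)[C@@H](OC(=O)OC(C)(C)C)CC2(C)C)C(C)(C)C[C@H](OC(=O)OC(C)(C)C)C1
F2 | step 8 | (3S,4S,3'R)-4-hydroxy-7,8,7',8'-tetradehydro-β,β-carotene-3,3'-diyl bis(tert-butyl carbonate) (trans) | CC1=C(C#C/C(C)=C/C=C/C(C)=C/C=C/C=C(C)/C=C/C=C(\C)C#CC2=C(C)[C@H](O)[C@@H](OC(=O)OC(C)(C)C)CC2(C)C)C(C)(C)C[C@H](OC(=O)OC(C)(C)C)C1
F3 | step 6 | tert-butyl (1R)-4-hydroxy-3,3,5-trimethyl-4-(3,7,12,16-tetramethyloctadeca-3,5,7,9,11,13,15-heptaene-1,17-diyn-1-yl)cyclohexyl carbonate (all-E chain, epimers at C4 and C5 of the ring) | C#C/C(C)=C/C=C/C(C)=C/C=C/C=C(C)/C=C/C=C(\C)C#CC1(O)C(C)C[C@@H](OC(=O)OC(C)(C)C)CC1(C)C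
F4 | step 5 | (3E,5E,7E,9E,11E,13E,15E)-1,1,18,18-tetrabromo-3,7,12,16-tetramethyloctadeca-1,3,5,7,9,11,13,15,17-nonaene | BrC(Br)=C/C(C)=C/C=C/C(C)=C/C=C/C=C(C)/C=C/C=C(\C)C=C(Br)Br
A1 | direct plan | safranal | CC1=C(C=O)C(C)(C)CC=C1
A2 | direct plan | safranyl phenyl sulfone | CC1=C(CS(=O)(=O)c2ccccc2)C(C)(C)CC=C1
A3 | direct plan | tert-butyl(dimethyl){[(1R)-3,5,5-trimethyl-4-[(phenylsulfonyl)methyl]cyclohex-3-en-1-yl]oxy}silane | CC1=C(CS(=O)(=O)c2ccccc2)C(C)(C)C[C@H](O[Si](C)(C)C(C)(C)C)C1
A4 | direct plan | (6S)-6-[(tert-butyldimethylsilyl)oxy]-2,4,4-trimethyl-3-[(phenylsulfonyl)methyl]cyclohex-2-en-1-one | O=S(=O)(c1ccccc1)CC2=C(C)C(=O)[C@@H](O[Si](C)(C)C(C)(C)C)CC2(C)C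
A5 | direct plan | all-E crocetindial | O=C/C(C)=C/C=C/C(C)=C/C=C/C=C(C)/C=C/C=C(\C)C=O
A6 | direct plan | C40 bis(sulfone) with 8-benzoyloxy, 8'- and 4'-trimethylsilyloxy and 3,3'-bis(tert-butyldimethylsilyloxy) groups | CC1=C(C(S(=O)(=O)c2ccccc2)C(OC(=O)c2ccccc2)/C(C)=C/C=C/C(C)=C/C=C/C=C(C)/C=C/C=C(\C)C(O[Si](C)(C)C)C(S(=O)(=O)c2ccccc2)C2=C(C)[C@@H](O[Si](C)(C)C)[C@@H](O[Si](C)(C)C(C)(C)C)CC2(C)C)C(C)(C)C[C@H](O[Si](C)(C)C(C)(C)C)C1
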